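**Assumptions (one line each)**
- The target SMILES corresponds to (2S)-flavanone; I checked the CIP assignment from the SMILES. The only stereocenter is C2, and it is carried unchanged from commercial (2S)-naringenin.
- No step touches C2, but several steps use base or heat. I assume ee is checked by chiral HPLC after each such step.

## Retrosynthetic overview
1. Target ← acid removal of a 7-O-MOM group ← 2,2-dimethylchromene **8**.
2. Chromene **8** ← anodic dehydrogenative oxa-6π cyclization of one ortho-prenyl group of the 3',5'-diprenyl-4'-phenol **7**. This is the only ring formed in the route, and it is the key C–O bond.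
3. **7** ← cross-metathesis of diallyl phenol **6** with 2-methyl-2-butene. **6** ← two O-allylation/Claisen cycles on the 4'-OH of 7-O-MOM-naringenin **2**.
4. **2** ← selective 7-O-protection of (2S)-naringenin **1**. Rings A and C and the C2 stereocenter come pre-built from **1**.

## Route

**Step 1**
Reactants: **1**, (2S)-naringenin
Product: **2**, (2S)-7-O-(methoxymethyl)naringenin
Conditions: MOMCl (1.05 equiv), K2CO3 (1.1 equiv), DMF, 0 °C → rt, 2 h
Reagents that add atoms: MOMCl, ClCOC
Why: The 7-OH is the most acidic phenol (para to the C4 carbonyl) and is alkylated first. The 5-OH is chelated to the C4 carbonyl and inert. This is an SN2 alkylation with mild base and short time, so C2 is not touched.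

**Step 2**
Reactants: **2**
Product: **3**, 4'-O-allyl ether of **2**
Conditions: allyl bromide (1.5 equiv), K2CO3, acetone, 40 °C
Reagents that add atoms: allyl bromide, C=CCBr
Why: The 4'-OH is the only unhindered free phenol (5-OH is chelated). This is a Williamson etherification.

**Step 3**
Reactants: **3**
Product: **4**, 3'-allyl-4'-hydroxy compound
Conditions: o-dichlorobenzene, 180 °C (microwave), 1 h
Reagents that add atoms: none
Why: Aromatic Claisen [3,3] shift of an aryl allyl ether to the free ortho position. C2 is not involved.

**Step 4**
Reactants: **4**
Product: **5**, 3'-allyl-4'-O-allyl ether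
Conditions: allyl bromide (1.5 equiv), K2CO3, acetone, 50 °C
Reagents that add atoms: allyl bromide, C=CCBr
Why: Same Williamson etherification as Step 2, on the remaining 4'-OH.

**Step 5**
Reactants: **5**
Product: **6**, 3',5'-diallyl-4'-hydroxy compound
Conditions: o-dichlorobenzene, 180 °C (microwave), 1 h
Reagents that add atoms: none
Why: A second Claisen shift goes to the only remaining ortho carbon (C5'). This gives the symmetric diallylphenol.

**Step 6**
Reactants: **6**
Product: **7**, 3',5'-diprenyl-4'-hydroxy compound
Conditions: 2-methyl-2-butene (30 equiv), Hoveyda–Grubbs II (5 mol%), 1,4-benzoquinone (10 mol%), CH2Cl2, 40 °C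
Reagents that add atoms: 2-methyl-2-butene, CC=C(C)C (supplies the =CMe2 terminus; propene is released)
Why: Cross-metathesis of terminal allyl groups with a trisubstituted alkene is driven by volatile propene loss and gives prenyl arenes. Benzoquinone suppresses Ru–H alkene isomerization. The catalyst is achiral.

**Step 7**
Reactants: **7**
Product: **8**, 7-O-MOM-protected chromeno-prenyl flavanone (3',4'-fused 2,2-dimethyl-2H-chromene, 5'-prenyl)
Conditions: graphite anode, Pt cathode, undivided cell, constant current (about 2.2 F/mol), nBu4NPF6 (0.1 M), HFIP/CH2Cl2 1:4, 2,6-lutidine (0.5 equiv), rt, N2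
Reagents that add atoms: none (net loss of H2 at the cathode)
Why: Proposed new method: anodic oxidation of the 2,6-dialkyl-4-alkylphenol in HFIP gives a phenoxyl radical cation. Loss of a proton and a second electron from the doubly activated benzylic/allylic CH2 of one ortho-prenyl group gives an o-quinone methide conjugated to the prenyl alkene (a 1-oxatriene). This undergoes spontaneous thermal 6π-oxa-electrocyclization to the 2,2-dimethyl-2H-chromene, and the cathode reduces the protons to H2. The closest known reactions are DDQ-type dehydrogenative cyclization of o-prenylphenols and anodic o-quinone methide generation from 2-alkylphenols. Cyclization consumes the free phenol, so only one chromene can form and the second prenyl is preserved. C2 is not involved, and the 7-OMOM ring is more electron-poor than the hindered trialkylphenol.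

**Step 8**
Reactants: **8**
Product: **9**, target (2S)-5,7-dihydroxy-flavanone with 3',4'-(2,2-dimethylchromeno) and 5'-prenyl
Conditions: 2 M HCl (aq)/MeOH/THF (1:2:2), 35 °C, 4 h
Reagents that add atoms: none
Why: Acid hydrolysis of the aryl MOM acetal. Flavanones do not racemize under acid, and the prenyl and chromene alkenes survive these mild conditions.

## Checks performed
- Ring sizes and substituents: the B ring of **9** carries the C1' flavanone link, C3' chromene CH=, C4'–O–CMe2, and C5' prenyl. This matches the target SMILES.
- Formula: C15H12O5 (naringenin) plus two C5H8 units, minus H2, gives C25H26O5 for **9**.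
- Atom accounting: every step's product follows from its reactants and the listed reagents.
- Functional-group survival: the 5-OH is chelated and untouched until the end. The MOM group survives the base steps, the Claisen steps, the metathesis and the electrolysis. The chromene and prenyl alkenes survive the final mild acid.
- Stereocenter: C2 is set only by **1** and is never a reaction site.

## Compound list
1 | (2S)-naringenin | Oc1ccc([C@@H]2CC(=O)c3c(O)cc(O)cc3O2)cc1 | starting material
2 | (2S)-7-O-MOM-naringenin | Oc1ccc([C@@H]2CC(=O)c3c(O)cc(OCOC)cc3O2)cc1 | intermediate
3 | (2S)-4'-O-allyl-7-O-MOM-naringenin | C=CCOc1ccc([C@@H]2CC(=O)c3c(O)cc(OCOC)cc3O2)cc1 | intermediate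
4 | (2S)-3'-allyl-7-O-MOM-naringenin | C=CCc1cc([C@@H]2CC(=O)c3c(O)cc(OCOC)cc3O2)ccc1O | intermediate
5 | (2S)-3'-allyl-4'-O-allyl-7-O-MOM-naringenin | C=CCOc1ccc([C@@H]2CC(=O)c3c(O)cc(OCOC)cc3O2)cc1CC=C | intermediate
6 | (2S)-3',5'-diallyl-7-O-MOM-naringenin | C=CCc1cc([C@@H]2CC(=O)c3c(O)cc(OCOC)cc3O2)cc(CC=C)c1O | intermediate
7 | (2S)-3',5'-diprenyl-7-O-MOM-naringenin | CC(C)=CCc1cc([C@@H]2CC(=O)c3c(O)cc(OCOC)cc3O2)cc(CC=C(C)C)c1O | intermediate
8 | (2S)-7-O-MOM chromeno-prenyl flavanone | CC(C)=CCc1cc([C@@H]2CC(=O)c3c(O)cc(OCOC)cc3O2)cc2c1OC(C)(C)C=C2 | intermediate
9 | Target: (2S)-5,7-dihydroxy-5'-prenyl-3',4'-(2,2-dimethylpyrano)flavanone | CC(C)=CCc1cc([C@@H]2CC(=O)c3c(O)cc(O)cc3O2)cc2c1OC(C)(C)C=C2 | target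

## Totals
Total steps: 8. Longest linear sequence: 8.

## Three steps most likely to fail
1. **Step 7 (proposed new electrochemical cyclization).**
   - Risks: over-oxidation of the product chromene, oxidation of the tertiary p-hydroxybenzylic C2–H (which would give a p-quinone methide and lose stereochemistry), or competing oxidation of the A ring.
   - Fallback (known chemistry): from **4**, O-alkylate with 3-chloro-3-methylbut-1-yne (CuI, DBU), then do a thermal propargyl Claisen/6π cyclization to form the chromene at C5' while the allyl group stays. Then do the Step 6 cross-metathesis and the Step 8 deprotection.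
2. **Step 5 (and equally Step 3), the Claisen shifts.**
   - Risks: at 180 °C the flavanone can ring-open and racemize, and the second Claisen is more hindered.
   - Fallback: replace each O-allylation/Claisen pair with room-temperature Pd(0)/Et3B ortho-C-allylation of the phenol with allyl alcohol, a Tamaru-type reaction that involves no heat or O-alkylation.
3. **Step 6, the double cross-metathesis.**
   - Risks: incomplete conversion (mono-prenyl/mono-allyl mixtures), allyl-to-propenyl isomerization, and free-phenol interference.
   - Fallback: take **6** through Lemieux–Johnson cleavage to the bis(arylacetaldehyde), then a Wittig reaction with isopropylidene-triphenylphosphorane to install both prenyl groups. This is olefination instead of metathesis.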